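## Retrosynthetic overview

- The target comes from global desilylation of its tris-silyl ether. The C3–benzyl bond is then cut: a trans-selective alkylation of a (4R)-butyrolactone enolate with a 4-silyloxy-3-methoxybenzyl bromide joins the two aryl halves late.
- The lactone is the only ring built. It is closed before the coupling by lactonisation of a γ-hydroxy tert-butyl ester, which comes from an Evans syn aldol between a succinyl oxazolidinone and O-silyl vanillin.
- The aldol sets lactone C4 and the carbinol carbon; the alkylation sets C3.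
- Both aryl pieces come from vanillin, made from catechol via guaiacol. The imide comes from L-valinol, diethyl carbonate, succinic anhydride and tert-butanol.
- Ring order: arene rings are present from catechol; the oxazolidinone (auxiliary, later removed) is made next; the butyrolactone is closed last.

Assumption: the SMILES is read as (3R,4R) in the lactone (3,4-trans) with an (S)-configured carbinol carbon; TBS = tert-butyldimethylsilyl throughout.

## Route

Step 1
Reactants: 1 catechol (benzene-1,2-diol)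
Product: 2 guaiacol (2-methoxyphenol)
Conditions: MeI (1.0 equiv), K2CO3 (1.0 equiv), acetone, reflux; 1 in twofold excess, recovered by aqueous wash
Reagents that add atoms: iodomethane, CI
Why: Williamson ether synthesis (SN2 on MeI by the catechol monoanion), held at the mono-ether by running MeI as the limiting reagent against excess diol.

Step 2
Reactants: 2 guaiacol
Product: 4 vanillin (4-hydroxy-3-methoxybenzaldehyde), via 4-hydroxy-3-methoxymandelic acid 3 (not isolated)
Conditions: OHC-CO2H (50% aq.), NaOH, H2O, 30 °C; then CuSO4 (5 mol %), O2 (air), NaOH aq., 95 °C; then H2SO4 to pH 3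
Reagents that add atoms: glyoxylic acid, O=CC(=O)O
Why: Electrophilic hydroxyalkylation of the phenolate para to its oxygen by glyoxylate, followed by copper-catalysed aerobic oxidative decarboxylation of the mandelate, is the established two-stage guaiacol-to-vanillin process.

Step 3
Reactants: 4 vanillin
Product: 5 4-[(tert-butyldimethylsilyl)oxy]-3-methoxybenzaldehyde
Conditions: TBSCl, imidazole, DMF, rt
Reagents that add atoms: tert-butyldimethylsilyl chloride, CC(C)(C)[Si](C)(C)Cl
Why: Imidazole-promoted silylation of the phenol gives an ether that survives the boron enolate, hydride and amide-base steps and is removed by fluoride at the end.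

Step 4
Reactants: 5 4-[(tert-butyldimethylsilyl)oxy]-3-methoxybenzaldehyde
Product: 6 {4-[(tert-butyldimethylsilyl)oxy]-3-methoxyphenyl}methanol
Conditions: NaBH4, EtOH, 0 °C
Reagents that add atoms: none
Why: Chemoselective borohydride reduction of the aldehyde gives the benzylic alcohol and leaves the aryl silyl ether intact at 0 °C.

Step 5
Reactants: 6 {4-[(tert-butyldimethylsilyl)oxy]-3-methoxyphenyl}methanol
Product: 7 [4-(bromomethyl)-2-methoxyphenoxy](tert-butyl)dimethylsilane
Conditions: CBr4, PPh3, CH2Cl2, 0 °C; used at once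
Reagents that add atoms: tetrabromomethane, BrC(Br)(Br)Br
Why: Appel bromination (SN2 on the alkoxyphosphonium ion) runs under neutral conditions and so avoids HBr, which would strip the silyl ether from this electron-rich benzylic bromide.

Step 6
Reactants: 8 L-valinol ((2S)-2-amino-3-methylbutan-1-ol)
Product: 9 (4S)-4-(propan-2-yl)-1,3-oxazolidin-2-one
Conditions: (EtO)2CO, K2CO3 (cat.), 135 °C, EtOH distilled off
Reagents that add atoms: diethyl carbonate, CCOC(=O)OCC
Why: Double acyl substitution on diethyl carbonate by the amino alcohol (carbamate formation then ring closure) gives the Evans auxiliary with the valinol stereocentre untouched.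

Step 7
Reactants: 10 succinic anhydride
Product: 11 4-tert-butoxy-4-oxobutanoic acid (mono-tert-butyl succinate)
Conditions: tBuOH, N-hydroxysuccinimide (cat.), 4-(dimethylamino)pyridine (cat.), Et3N, toluene, reflux
Reagents that add atoms: tert-butanol, CC(C)(C)O
Why: Nucleophile-catalysed alcoholysis (ring opening) of the cyclic anhydride by tert-butanol stops cleanly at the half ester.

Step 8
Reactants: 11 4-tert-butoxy-4-oxobutanoic acid; 9 (4S)-4-(propan-2-yl)-1,3-oxazolidin-2-one
Product: 13 tert-butyl 4-oxo-4-[(4S)-2-oxo-4-(propan-2-yl)-1,3-oxazolidin-3-yl]butanoate, via mixed pivalic anhydride 12 (not isolated)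
Conditions: PivCl, Et3N, THF, −20 °C; then 9, LiCl, rt
Reagents that add atoms: none
Why: N-acylation of the oxazolidinone through the mixed anhydride transfers only the succinyl group because the hindered pivaloyl carbonyl is not attacked.

Step 9
Reactants: 13 tert-butyl 4-oxo-4-[(4S)-2-oxo-4-(propan-2-yl)-1,3-oxazolidin-3-yl]butanoate; 5 4-[(tert-butyldimethylsilyl)oxy]-3-methoxybenzaldehyde
Product: 15 tert-butyl (3S)-3-[(S)-(4-TBSO-3-methoxyphenyl)(hydroxy)methyl]-4-oxo-4-[(4S)-2-oxo-4-(propan-2-yl)-1,3-oxazolidin-3-yl]butanoate, via Z-dibutylboron enolate 14 (not isolated)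
Conditions: Bu2BOTf, iPr2NEt, CH2Cl2, 0 °C; then 5, −78 → 0 °C; then pH 7 buffer, MeOH, 30% H2O2, 0 °C
Reagents that add atoms: none
Why: In this Evans syn aldol reaction the Z-boron enolate reacts through a closed Zimmerman–Traxler chair on the face away from the isopropyl group, which sets both new stereocentres, (3S) at the future lactone C4 and (S) at the carbinol carbon, while the hindered tert-butyl ester does not lactonise.

Step 10
Reactants: 15 the syn aldol adduct
Product: 16 tert-butyl (3S)-3-[(S)-(TBSO)(4-TBSO-3-methoxyphenyl)methyl]-4-oxo-4-[(4S)-2-oxo-4-(propan-2-yl)-1,3-oxazolidin-3-yl]butanoate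
Conditions: TBSOTf (1.2 equiv), 2,6-lutidine, CH2Cl2, −78 → −20 °C
Reagents that add atoms: tert-butyldimethylsilyl trifluoromethanesulfonate, CC(C)(C)[Si](C)(C)OS(=O)(=O)C(F)(F)F
Why: Silyl triflate silylation of the hindered secondary benzylic alcohol at low temperature blocks retro-aldol cleavage and keeps this hydroxyl out of the later lactonisation.

Step 11
Reactants: 16 the silylated aldol imide
Product: 17 tert-butyl (3R,4S)-4-(TBSO)-4-(4-TBSO-3-methoxyphenyl)-3-(hydroxymethyl)butanoate
Conditions: LiBH4, MeOH (1 equiv), THF, 0 °C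
Reagents that add atoms: none
Why: Reductive cleavage of the N-acyl oxazolidinone by LiBH4 attacks the activated imide carbonyl much faster than the tert-butyl ester, so the primary alcohol forms without touching either stereocentre and the auxiliary is released for reuse.

Step 12
Reactants: 17 the γ-hydroxy tert-butyl ester
Product: 18 (4R)-4-[(S)-(TBSO)(4-TBSO-3-methoxyphenyl)methyl]oxolan-2-one
Conditions: 10-camphorsulfonic acid (10 mol %), CH2Cl2, rt
Reagents that add atoms: none
Why: Acid-catalysed intramolecular transesterification (5-exo lactonisation) closes the butyrolactone on the only free hydroxyl, so the ring oxygen is the primary one and no stereocentre is involved.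

Step 13
Reactants: 18 (4R)-4-[(S)-(TBSO)(4-TBSO-3-methoxyphenyl)methyl]oxolan-2-one; 7 [4-(bromomethyl)-2-methoxyphenoxy](tert-butyl)dimethylsilane
Product: 20 (3R,4R)-3-(4-TBSO-3-methoxybenzyl)-4-[(S)-(TBSO)(4-TBSO-3-methoxyphenyl)methyl]oxolan-2-one, via lithium lactone enolate 19 (not isolated)
Conditions: LiN(SiMe3)2 (1.1 equiv), THF, −78 °C; then 7 (1.3 equiv), DMPU, −78 → −40 °C
Reagents that add atoms: none
Why: SN2 alkylation of the lactone lithium enolate by the benzylic bromide takes place on the face anti to the bulky C4 substituent, which sets C3 as (R), trans to C4, and joins the two aryl halves.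

Step 14
Reactants: 20 the tris-TBS lactone
Product: 21 (3R,4R)-3-(4-hydroxy-3-methoxybenzyl)-4-[(S)-hydroxy(4-hydroxy-3-methoxyphenyl)methyl]oxolan-2-one
Conditions: Bu4NF, AcOH (1:1, 4 equiv each), THF, 0 °C → rt
Reagents that add atoms: none
Why: Fluoride-mediated desilylation cleaves all three Si–O bonds, and the acetic acid buffer avoids both phenoxide-driven lactone opening and acid-driven benzylic ionisation of the free product.

## Compound list

1 | catechol (benzene-1,2-diol) | Oc1ccccc1O | starting material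
2 | guaiacol (2-methoxyphenol) | COc1ccccc1O | intermediate
3 | 4-hydroxy-3-methoxymandelic acid, racemic, present as its sodium salt (not isolated) | COc1cc(C(O)C(=O)O)ccc1O | intermediate
4 | vanillin (4-hydroxy-3-methoxybenzaldehyde) | COc1cc(C=O)ccc1O | intermediate
5 | 4-[(tert-butyldimethylsilyl)oxy]-3-methoxybenzaldehyde | COc1cc(C=O)ccc1O[Si](C)(C)C(C)(C)C | intermediate
6 | {4-[(tert-butyldimethylsilyl)oxy]-3-methoxyphenyl}methanol | COc1cc(CO)ccc1O[Si](C)(C)C(C)(C)C | intermediate
7 | [4-(bromomethyl)-2-methoxyphenoxy](tert-butyl)dimethylsilane | COc1cc(CBr)ccc1O[Si](C)(C)C(C)(C)C | intermediate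
8 | L-valinol, (2S)-2-amino-3-methylbutan-1-ol | CC(C)[C@H](N)CO | starting material
9 | (4S)-4-(propan-2-yl)-1,3-oxazolidin-2-one | CC(C)[C@H]1COC(=O)N1 | intermediate
10 | succinic anhydride (oxolane-2,5-dione) | O=C1CCC(=O)O1 | starting material
11 | 4-tert-butoxy-4-oxobutanoic acid | CC(C)(C)OC(=O)CCC(=O)O | intermediate
12 | 4-tert-butoxy-4-oxobutanoic 2,2-dimethylpropanoic anhydride (not isolated) | CC(C)(C)OC(=O)CCC(=O)OC(=O)C(C)(C)C | intermediate
13 | tert-butyl 4-oxo-4-[(4S)-2-oxo-4-(propan-2-yl)-1,3-oxazolidin-3-yl]butanoate | CC(C)(C)OC(=O)CCC(=O)N1[C@@H](C(C)C)COC1=O | intermediate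
14 | Z-dibutylboron enolate of 13 (not isolated) | CCCCB(CCCC)O/C(=C\CC(=O)OC(C)(C)C)N1[C@@H](C(C)C)COC1=O | intermediate
15 | tert-butyl (3S)-3-[(S)-{4-[(tert-butyldimethylsilyl)oxy]-3-methoxyphenyl}(hydroxy)methyl]-4-oxo-4-[(4S)-2-oxo-4-(propan-2-yl)-1,3-oxazolidin-3-yl]butanoate | CC(C)(C)OC(=O)C[C@H](C(=O)N1[C@@H](C(C)C)COC1=O)[C@H](O)c1ccc(O[Si](C)(C)C(C)(C)C)c(OC)c1 | intermediate
16 | tert-butyl (3S)-3-[(S)-[(tert-butyldimethylsilyl)oxy]{4-[(tert-butyldimethylsilyl)oxy]-3-methoxyphenyl}methyl]-4-oxo-4-[(4S)-2-oxo-4-(propan-2-yl)-1,3-oxazolidin-3-yl]butanoate | CC(C)(C)OC(=O)C[C@H](C(=O)N1[C@@H](C(C)C)COC1=O)[C@H](O[Si](C)(C)C(C)(C)C)c1ccc(O[Si](C)(C)C(C)(C)C)c(OC)c1 | intermediate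
17 | tert-butyl (3R,4S)-4-[(tert-butyldimethylsilyl)oxy]-4-{4-[(tert-butyldimethylsilyl)oxy]-3-methoxyphenyl}-3-(hydroxymethyl)butanoate | CC(C)(C)OC(=O)C[C@H](CO)[C@H](O[Si](C)(C)C(C)(C)C)c1ccc(O[Si](C)(C)C(C)(C)C)c(OC)c1 | intermediate
18 | (4R)-4-[(S)-[(tert-butyldimethylsilyl)oxy]{4-[(tert-butyldimethylsilyl)oxy]-3-methoxyphenyl}methyl]oxolan-2-one | O=C1C[C@H](CO1)[C@H](O[Si](C)(C)C(C)(C)C)c1ccc(O[Si](C)(C)C(C)(C)C)c(OC)c1 | intermediate
19 | lithium enolate of 18 (not isolated) | [Li]OC1=C[C@H](CO1)[C@H](O[Si](C)(C)C(C)(C)C)c1ccc(O[Si](C)(C)C(C)(C)C)c(OC)c1 | intermediate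
20 | (3R,4R)-3-{4-[(tert-butyldimethylsilyl)oxy]-3-methoxybenzyl}-4-[(S)-[(tert-butyldimethylsilyl)oxy]{4-[(tert-butyldimethylsilyl)oxy]-3-methoxyphenyl}methyl]oxolan-2-one | COc1cc(C[C@H]2C(=O)OC[C@@H]2[C@H](O[Si](C)(C)C(C)(C)C)c2ccc(O[Si](C)(C)C(C)(C)C)c(OC)c2)ccc1O[Si](C)(C)C(C)(C)C | intermediate
21 | (3R,4R)-3-(4-hydroxy-3-methoxybenzyl)-4-[(S)-hydroxy(4-hydroxy-3-methoxyphenyl)methyl]oxolan-2-one | COc1cc(C[C@H]2C(=O)OC[C@@H]2[C@H](O)c2ccc(O)c(OC)c2)ccc1O | target

## Step count and risks

Total steps: 14.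
Longest linear sequence: 9 steps (1, 2, 3, 9, 10, 11, 12, 13, 14, from catechol to the target). The side branches are steps 4 and 5 (bromide), step 6 (auxiliary), and steps 7 and 8 (imide).

**Risk 1, step 2.** The aqueous hydroxyalkylation gives some ortho isomer and bis-adduct, and the oxidative decarboxylation can stall or over-oxidise. The fallback sets out from 2 and comes back at 5. Para-bromination of 2 with Bu4NBr3 in CH2Cl2/MeOH gives 4-bromo-2-methoxyphenol F1. Silylation with TBSCl and imidazole gives (4-bromo-2-methoxyphenoxy)(tert-butyl)dimethylsilane F2. Bromine–lithium exchange with n-BuLi in THF at −78 °C gives [4-(tert-butyldimethylsilyloxy)-3-methoxyphenyl]lithium F3, which is formylated with DMF to give 5 directly.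

**Risk 2, step 12.** The tert-butyl ester may lactonise too slowly under mild acid, while stronger acid can ionise the electron-rich benzylic silyl ether. The fallback sets out from 9 and comes back at 18, replacing the ester by an alkene that is cleaved oxidatively.
- N-acylation of 9 (n-BuLi, THF, −78 °C, pent-4-enoyl chloride) gives (4S)-3-(pent-4-enoyl)-4-(propan-2-yl)-1,3-oxazolidin-2-one F4.
- The same Bu2BOTf/iPr2NEt aldol with 5 gives the syn adduct (4S)-3-[(2S,3S)-2-allyl-3-hydroxy-3-(4-TBSO-3-methoxyphenyl)propanoyl]-4-(propan-2-yl)-1,3-oxazolidin-2-one F5.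
- TBSOTf and 2,6-lutidine give its silyl ether F6.
- LiBH4 gives (2R)-2-[(S)-(TBSO)(4-TBSO-3-methoxyphenyl)methyl]pent-4-en-1-ol F7.
- OsO4 (cat.), NaIO4 and 2,6-lutidine in dioxane/H2O cleave the alkene to an aldehyde that closes to the lactol (4R)-4-[(S)-(TBSO)(4-TBSO-3-methoxyphenyl)methyl]oxolan-2-ol F8.
- Oxidation with Pr4N[RuO4] (cat.) and N-methylmorpholine N-oxide gives 18.

**Risk 3, step 13.** Bromide 7 is labile, and the hindered enolate may alkylate slowly or twice. The fallback sets out from 18 and comes back at 20, replacing the SN2 step by an aldol addition and radical deoxygenation. The enolate of 18 (LiN(SiMe3)2, THF, −78 °C) adds to aldehyde 5 anti to the C4 substituent to give (3S,4R)-3-[hydroxy(4-TBSO-3-methoxyphenyl)methyl]-4-[(S)-(TBSO)(4-TBSO-3-methoxyphenyl)methyl]oxolan-2-one F9 as a mixture of carbinol epimers. 1,1'-Thiocarbonyldiimidazole with 4-(dimethylamino)pyridine (cat.) converts it to the O-benzylic imidazole-1-carbothioate F10. Barton–McCombie reduction (Bu3SnH, azobisisobutyronitrile, toluene, 90 °C) removes the benzylic oxygen and gives 20 with C3 unchanged.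

## Further compounds

F1 | step 2 | 4-bromo-2-methoxyphenol | COc1cc(Br)ccc1O
F2 | step 2 | (4-bromo-2-methoxyphenoxy)(tert-butyl)dimethylsilane | COc1cc(Br)ccc1O[Si](C)(C)C(C)(C)C
F3 | step 2 | [4-(tert-butyldimethylsilyloxy)-3-methoxyphenyl]lithium | COc1cc([Li])ccc1O[Si](C)(C)C(C)(C)C
F4 | step 12 | (4S)-3-(pent-4-enoyl)-4-(propan-2-yl)-1,3-oxazolidin-2-one | C=CCCC(=O)N1[C@@H](C(C)C)COC1=O
F5 | step 12 | (4S)-3-[(2S,3S)-2-allyl-3-hydroxy-3-{4-[(tert-butyldimethylsilyl)oxy]-3-methoxyphenyl}propanoyl]-4-(propan-2-yl)-1,3-oxazolidin-2-one | C=CC[C@H](C(=O)N1[C@@H](C(C)C)COC1=O)[C@H](O)c1ccc(O[Si](C)(C)C(C)(C)C)c(OC)c1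
F6 | step 12 | (4S)-3-[(2S,3S)-2-allyl-3-[(tert-butyldimethylsilyl)oxy]-3-{4-[(tert-butyldimethylsilyl)oxy]-3-methoxyphenyl}propanoyl]-4-(propan-2-yl)-1,3-oxazolidin-2-one | C=CC[C@H](C(=O)N1[C@@H](C(C)C)COC1=O)[C@H](O[Si](C)(C)C(C)(C)C)c1ccc(O[Si](C)(C)C(C)(C)C)c(OC)c1
F7 | step 12 | (2R)-2-[(S)-[(tert-butyldimethylsilyl)oxy]{4-[(tert-butyldimethylsilyl)oxy]-3-methoxyphenyl}methyl]pent-4-en-1-ol | C=CC[C@H](CO)[C@H](O[Si](C)(C)C(C)(C)C)c1ccc(O[Si](C)(C)C(C)(C)C)c(OC)c1
F8 | step 12 | (4R)-4-[(S)-[(tert-butyldimethylsilyl)oxy]{4-[(tert-butyldimethylsilyl)oxy]-3-methoxyphenyl}methyl]oxolan-2-ol, anomer mixture | OC1C[C@H](CO1)[C@H](O[Si](C)(C)C(C)(C)C)c1ccc(O[Si](C)(C)C(C)(C)C)c(OC)c1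
F9 | step 13 | (3S,4R)-3-[hydroxy{4-[(tert-butyldimethylsilyl)oxy]-3-methoxyphenyl}methyl]-4-[(S)-[(tert-butyldimethylsilyl)oxy]{4-[(tert-butyldimethylsilyl)oxy]-3-methoxyphenyl}methyl]oxolan-2-one, carbinol epimers | COc1cc(C(O)[C@H]2C(=O)OC[C@@H]2[C@H](O[Si](C)(C)C(C)(C)C)c2ccc(O[Si](C)(C)C(C)(C)C)c(OC)c2)ccc1O[Si](C)(C)C(C)(C)C
F10 | step 13 | O-[{4-[(tert-butyldimethylsilyl)oxy]-3-methoxyphenyl}{(3S,4R)-4-[(S)-[(tert-butyldimethylsilyl)oxy]{4-[(tert-butyldimethylsilyl)oxy]-3-methoxyphenyl}methyl]-2-oxooxolan-3-yl}methyl] 1H-imidazole-1-carbothioate | COc1cc(C(OC(=S)n2ccnc2)[C@H]2C(=O)OC[C@@H]2[C@H](O[Si](C)(C)C(C)(C)C)c2ccc(O[Si](C)(C)C(C)(C)C)c(OC)c2)ccc1O[Si](C)(C)C(C)(C)C
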